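## Retrosynthetic overview

1. Target 21 ⇐ syn reduction of the C2 ketone ⇐ acylation of C10–OH ⇐ hydroxy ester 19.
2. Key step: 19 ⇐ epoxy-norcarane 17 by a carboxylate-terminated cyclopropylcarbinyl-to-homoallyl ring expansion (six- to seven-membered ring; sets C6, creates C8=C9, frees 10-OH).
3. 17 ⇐ epoxidation of vinylcyclopropane 16 ⇐ PtCl2 cycloisomerisation of enyne 14 (six-membered ring and cyclopropane formed together).
4. 14 ⇐ three-component coupling of cyclopentenone 9 with a vinyl unit (C6, C7) and a but-2-ynyl unit (C10, C9, C8, C8-methyl).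
5. 9 ⇐ (R)-4-silyloxycyclopentenone 1 (methylation, isopropyl addition, carbonyl transposition). Ring order: cyclopentane (bought), cyclohexene plus cyclopropane (step 7), cycloheptene by expansion (step 9).

Assumption and notation: silyl ether 1 is bought as such. Locants are daucane locants: C1 methyl-bearing ring-fusion carbon, C2–C4 the other cyclopentane carbons, C5 ring-fusion CH, C6–C10 the large ring (C8 carries the methyl, C10 is bonded to C1). In 15–17, C7 is the cyclopropane CH2 bridging C6 and C8. α is the face of the C1 methyl, β the opposite face.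

## Route

Step 1
Reactants: 1 (R)-4-(tert-butyldimethylsilyloxy)cyclopent-2-en-1-one; 2 methylmagnesium bromide
Product: 4 (R)-4-(tert-butyldimethylsilyloxy)-3-methylcyclopent-2-en-1-one, via trimethylsilyl enol ether 3 (not isolated)
Conditions: CuI (10 mol %), Me3SiCl, THF, −78 °C; then Pd(OAc)2 (1.05 equiv), MeCN, 25 °C
Reagents that add atoms: none
Why: Copper-catalysed 1,4-addition with in situ silyl trapping followed by Saegusa–Ito oxidation of 3 reinstalls the enone with the new β-methyl group; the silyloxy stereocentre is untouched and the methyl stereocentre of 3 is erased.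

Step 2
Reactants: 4 (R)-4-(tert-butyldimethylsilyloxy)-3-methylcyclopent-2-en-1-one; 5 isopropylmagnesium chloride
Product: 6 (1R,4R)-4-(tert-butyldimethylsilyloxy)-3-methyl-1-(propan-2-yl)cyclopent-2-en-1-ol
Conditions: LaCl3·2LiCl (0.3 equiv), THF, 0 °C
Reagents that add atoms: none
Why: Lanthanide-promoted Grignard 1,2-addition (no enolisation, reduction or 1,4-addition) occurs on the face opposite the silyloxy group, so the new tertiary carbinol (future C4) has OH cis to OTBS.

Step 3
Reactants: 6 (1R,4R)-4-(tert-butyldimethylsilyloxy)-3-methyl-1-(propan-2-yl)cyclopent-2-en-1-ol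
Product: 7 (1R,4R)-3-methyl-1-(propan-2-yl)cyclopent-2-ene-1,4-diol
Conditions: Bu4NF, THF, 0 °C
Reagents that add atoms: none
Why: Fluoride desilylation of the secondary silyl ether; no stereocentre is touched.

Step 4
Reactants: 7 (1R,4R)-3-methyl-1-(propan-2-yl)cyclopent-2-ene-1,4-diol
Product: 8 (R)-4-hydroxy-2-methyl-4-(propan-2-yl)cyclopent-2-en-1-one
Conditions: MnO2, CH2Cl2, 25 °C
Reagents that add atoms: none
Why: MnO2 oxidises only the secondary allylic alcohol, which completes the carbonyl transposition and leaves the tertiary carbinol stereocentre intact.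

Step 5
Reactants: 8 (R)-4-hydroxy-2-methyl-4-(propan-2-yl)cyclopent-2-en-1-one
Product: 9 (R)-2-methyl-4-(propan-2-yl)-4-(trimethylsilyloxy)cyclopent-2-en-1-one
Conditions: Me3SiCl, imidazole, DMF, 0 → 25 °C
Reagents that add atoms: chlorotrimethylsilane C[Si](C)(C)Cl
Why: Silylation of the tertiary alcohol prevents alkoxide formation, and hence retro-aldol racemisation, in the organometallic step that follows.

Step 6
Reactants: 9 (R)-2-methyl-4-(propan-2-yl)-4-(trimethylsilyloxy)cyclopent-2-en-1-one; 10 vinylmagnesium bromide; 11 1-bromobut-2-yne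
Product: 14 (2R,3R,4R)-2-(but-2-yn-1-yl)-3-ethenyl-4-hydroxy-2-methyl-4-(propan-2-yl)cyclopentan-1-one, via bromomagnesium enolate 12 (not isolated), via silyl ether 13 (not isolated)
Conditions: CuBr·SMe2 (20 mol %), THF, −78 → −40 °C; then 11, DMPU, −40 → 0 °C; then 1 M HCl, THF, 25 °C
Reagents that add atoms: none
Why: Three-component coupling of the Noyori/Stork type: the vinyl group adds to C5 anti to the isopropyl group (syn to the smaller OSiMe3), the enolate is C-alkylated anti to the new vinyl group to form the C1 quaternary centre, and the acidic work-up cleaves the tertiary silyl ether.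

Step 7
Reactants: 14 (2R,3R,4R)-2-(but-2-yn-1-yl)-3-ethenyl-4-hydroxy-2-methyl-4-(propan-2-yl)cyclopentan-1-one
Product: 16 tricyclic vinylcyclopropane ketone (trans-hydrind-9-en-2-one with C7 bridging C6 and C8 on the β face; 1α,8α-dimethyl; 4α-OH; 4β-isopropyl), via platinum carbene 15 (not isolated)
Conditions: PtCl2 (5 mol %), toluene, 80 °C
Reagents that add atoms: none
Why: Platinum-catalysed enyne cycloisomerisation: 6-endo attack of the vinyl group on the activated alkyne gives carbene 15, and a 1,2-hydride shift from C10 releases PtCl2 and the C9=C10 alkene; 5-exo closure is excluded because it would form a trans-fused bicyclo[3.3.0]octane, and C7 forms on the face away from the axial C1 methyl.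

Step 8
Reactants: 16 tricyclic vinylcyclopropane ketone
Product: 17 9β,10β-epoxide of 16
Conditions: dimethyldioxirane, acetone, −20 °C
Reagents that add atoms: dimethyldioxirane CC1(C)OO1
Why: Neutral dioxirane epoxidation of the only alkene, from the face opposite the axial C1 methyl that flanks C10, gives the β-epoxide cis to the cyclopropane without acid that would open it.

Step 9
Reactants: 17 9β,10β-epoxide of 16; 18 angelic acid ((Z)-2-methylbut-2-enoic acid)
Product: 19 (1S,4R,5S,6S,10R)-4,10-dihydroxy-2-oxodauc-8-en-6-yl (Z)-2-methylbut-2-enoate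
Conditions: 18 (3 equiv), (PhO)2P(O)OH (10 mol %), toluene, 0 → 25 °C
Reagents that add atoms: none
Why: Proposed new method: hydrogen-bond activation of the epoxide oxygen by the phosphoric acid–carboxylic acid pair lets the C9–O bond ionise with cyclopropane participation; direct SN2 at C9 or C10 is blocked (both flanked by quaternary carbons, rear faces under the C1 and C8 methyls), so the carboxylate attacks the distal cyclopropane carbon C6 anti to the breaking C6–C8 bond (homo-SN2′), expanding the six-membered ring to the cycloheptene with inversion at C6 (6β-ester), a new C8=C9 alkene and the 10β-OH retained; cleavage of the internal bond is preferred because charge develops at secondary C6 and not at primary C7; the closest known reactions are the acid-induced homoallylic opening of 2-carene oxide, the solvolytic 2-norcaranyl to cyclohept-3-enyl rearrangement and the phosphoric-acid-catalysed opening of epoxides by carboxylic acids.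

Step 10
Reactants: 19 (1S,4R,5S,6S,10R)-4,10-dihydroxy-2-oxodauc-8-en-6-yl (Z)-2-methylbut-2-enoate; 18 angelic acid
Product: 20 (1S,4R,5S,6S,10R)-4-hydroxy-2-oxodauc-8-ene-6,10-diyl bis[(Z)-2-methylbut-2-enoate]
Conditions: 18, 2,4,6-trichlorobenzoyl chloride, Et3N, toluene, 25 °C; then 19, 80 °C
Reagents that add atoms: none
Why: Yamaguchi-type mixed-anhydride esterification without DMAP acylates the secondary allylic C10–OH (the tertiary C4–OH is inert and C2 is still a ketone), under conditions that avoid Z-to-E isomerisation of the angelate.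

Step 11
Reactants: 20 (1S,4R,5S,6S,10R)-4-hydroxy-2-oxodauc-8-ene-6,10-diyl bis[(Z)-2-methylbut-2-enoate]
Product: 21 (1R,2R,4R,5S,6S,10R)-2,4-dihydroxydauc-8-ene-6,10-diyl bis[(Z)-2-methylbut-2-enoate]
Conditions: Et2BOMe, NaBH4, THF–MeOH, −78 °C; MeOH co-evaporation
Reagents that add atoms: none
Why: Narasaka–Prasad reduction: the boron chelate between C4–OH and the C2 ketone is attacked by hydride from the β face (also the face opposite the C1 methyl), giving the 2α-alcohol syn to the 4α-OH, while the enoate esters survive at −78 °C.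

## Compound list

1 | (R)-4-(tert-butyldimethylsilyloxy)cyclopent-2-en-1-one | O=C1C=C[C@H](O[Si](C)(C)C(C)(C)C)C1 | starting material
2 | methylmagnesium bromide | C[Mg]Br | starting material
3 | (3R,4R)-4-(tert-butyldimethylsilyloxy)-3-methyl-1-(trimethylsilyloxy)cyclopent-1-ene (3,4-trans) | C[C@@H]1C=C(O[Si](C)(C)C)C[C@H]1O[Si](C)(C)C(C)(C)C | intermediate
4 | (R)-4-(tert-butyldimethylsilyloxy)-3-methylcyclopent-2-en-1-one | CC1=CC(=O)C[C@H]1O[Si](C)(C)C(C)(C)C | intermediate
5 | isopropylmagnesium chloride | CC(C)[Mg]Cl | starting material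
6 | (1R,4R)-4-(tert-butyldimethylsilyloxy)-3-methyl-1-(propan-2-yl)cyclopent-2-en-1-ol | CC1=C[C@](O)(C(C)C)C[C@H]1O[Si](C)(C)C(C)(C)C | intermediate
7 | (1R,4R)-3-methyl-1-(propan-2-yl)cyclopent-2-ene-1,4-diol | CC1=C[C@](O)(C(C)C)C[C@H]1O | intermediate
8 | (R)-4-hydroxy-2-methyl-4-(propan-2-yl)cyclopent-2-en-1-one | CC1=C[C@](O)(C(C)C)CC1=O | intermediate
9 | (R)-2-methyl-4-(propan-2-yl)-4-(trimethylsilyloxy)cyclopent-2-en-1-one | CC1=C[C@](O[Si](C)(C)C)(C(C)C)CC1=O | intermediate
10 | vinylmagnesium bromide | C=C[Mg]Br | starting material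
11 | 1-bromobut-2-yne | CC#CCBr | starting material
12 | bromomagnesium enolate of (3R,4R)-3-ethenyl-2-methyl-4-(propan-2-yl)-4-(trimethylsilyloxy)cyclopentan-1-one | C=C[C@@H]1C(C)=C(O[Mg]Br)C[C@@]1(O[Si](C)(C)C)C(C)C | intermediate
13 | (2R,3R,4R)-2-(but-2-yn-1-yl)-3-ethenyl-2-methyl-4-(propan-2-yl)-4-(trimethylsilyloxy)cyclopentan-1-one | CC#CC[C@@]1(C)C(=O)C[C@@](O[Si](C)(C)C)(C(C)C)[C@@H]1C=C | intermediate
14 | (2R,3R,4R)-2-(but-2-yn-1-yl)-3-ethenyl-4-hydroxy-2-methyl-4-(propan-2-yl)cyclopentan-1-one | CC#CC[C@@]1(C)C(=O)C[C@@](O)(C(C)C)[C@@H]1C=C | intermediate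
15 | cyclopropyl platinum carbene (C9=PtCl2; β-cyclopropane C6–C7–C8; otherwise as 16) | C1C(=[Pt](Cl)Cl)[C@]2(C)C[C@@H]2[C@@H]3[C@]1(C)C(=O)C[C@@]3(O)C(C)C | intermediate
16 | tricyclic vinylcyclopropane ketone (trans-hydrind-9-en-2-one, C7 bridging C6 and C8 on the β face, 1α,8α-dimethyl, 4α-OH, 4β-isopropyl) | C1=C[C@]2(C)C[C@@H]2[C@@H]3[C@]1(C)C(=O)C[C@@]3(O)C(C)C | intermediate
17 | 9β,10β-epoxide of 16 | O1[C@@H]2[C@H]1[C@]3(C)C[C@@H]3[C@@H]4[C@]2(C)C(=O)C[C@@]4(O)C(C)C | intermediate
18 | angelic acid, (Z)-2-methylbut-2-enoic acid | C/C=C(/C)C(=O)O | starting material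
19 | (1S,4R,5S,6S,10R)-4,10-dihydroxy-2-oxodauc-8-en-6-yl (Z)-2-methylbut-2-enoate | C/C=C(/C)C(=O)O[C@H]1CC(C)=C[C@@H](O)[C@@]2(C)C(=O)C[C@@](O)(C(C)C)[C@H]12 | intermediate
20 | (1S,4R,5S,6S,10R)-4-hydroxy-2-oxodauc-8-ene-6,10-diyl bis[(Z)-2-methylbut-2-enoate] | C/C=C(/C)C(=O)O[C@H]1CC(C)=C[C@@H](OC(=O)/C(C)=C\C)[C@@]2(C)C(=O)C[C@@](O)(C(C)C)[C@H]12 | intermediate
21 | (1R,2R,4R,5S,6S,10R)-2,4-dihydroxydauc-8-ene-6,10-diyl bis[(Z)-2-methylbut-2-enoate] | C/C=C(/C)C(=O)O[C@H]1CC(C)=C[C@@H](OC(=O)/C(C)=C\C)[C@@]2(C)[C@H](O)C[C@@](O)(C(C)C)[C@H]12 | target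

## Step count and risks

Total step count: 11. Longest linear sequence: 11 steps (fully linear from 1).

Three steps most likely to fail:

Step 9, the new ring expansion. It may give Meinwald-type ketone, attack at C7, or 1,2-shift products instead of the 6-ester. The fallback uses known chemistry, sets out from 17 and returns at 20. Epoxide 17 is opened under classical solvolytic conditions (HClO4 cat., THF–water, 0 °C), the hydrative cyclopropylcarbinyl-to-homoallyl rearrangement long known for 2-carene oxide and 2-norcaranyl systems, to give (1S,4R,5S,6S,10R)-4,6,10-trihydroxydauc-8-en-2-one F1. Both secondary hydroxyls of F1 are then acylated in one operation with 18 under the step 10 conditions (2,4,6-trichlorobenzoyl chloride, Et3N, toluene, 80 °C) to give 20.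

Step 8, the face selectivity of the epoxidation. The cyclopropane on the β face opposes the C1 methyl on the α face, so the outcome is not secure. The fallback sets out from 16 and returns at 20. If the 9α,10α-epoxide F2 is the main product, it is opened as in step 9 (the C6 outcome does not depend on the epoxide face) to the 10-epi alcohol (1S,4R,5S,6S,10S)-4,10-dihydroxy-2-oxodauc-8-en-6-yl (Z)-2-methylbut-2-enoate F3. The C10 ester is then installed with inversion by a Mitsunobu reaction (18, PPh3, diisopropyl azodicarboxylate, toluene, 0 °C) to give 20.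

Step 6, the three-component coupling. The β-carbon is hindered, facial control rests on isopropyl against OSiMe3, and the quaternary alkylation is slow. The fallback sets out from 9 and returns at 14, decoupling the two bond formations. The conjugate addition is run with Me3SiCl present (10, CuBr·SMe2, Me3SiCl, THF, −78 °C) and the enol silane (3R,4R)-3-ethenyl-2-methyl-4-(propan-2-yl)-1,4-bis(trimethylsilyloxy)cyclopent-1-ene F4 is isolated. The lithium enolate is regenerated with MeLi (THF, 0 °C) and alkylated with 11 in THF–HMPA to give 13, and dilute HCl then gives 14.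

## Further compounds

F1 | step 9 | (1S,4R,5S,6S,10R)-4,6,10-trihydroxydauc-8-en-2-one | O[C@H]1CC(C)=C[C@@H](O)[C@@]2(C)C(=O)C[C@@](O)(C(C)C)[C@H]12
F2 | step 8 | 9α,10α-epoxide of 16 | O1[C@H]2[C@@H]1[C@]3(C)C[C@@H]3[C@@H]4[C@]2(C)C(=O)C[C@@]4(O)C(C)C
F3 | step 8 | (1S,4R,5S,6S,10S)-4,10-dihydroxy-2-oxodauc-8-en-6-yl (Z)-2-methylbut-2-enoate | C/C=C(/C)C(=O)O[C@H]1CC(C)=C[C@H](O)[C@@]2(C)C(=O)C[C@@](O)(C(C)C)[C@H]12
F4 | step 6 | (3R,4R)-3-ethenyl-2-methyl-4-(propan-2-yl)-1,4-bis(trimethylsilyloxy)cyclopent-1-ene | C=C[C@@H]1C(C)=C(O[Si](C)(C)C)C[C@@]1(O[Si](C)(C)C)C(C)C
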